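Remarks before the route. Tetralin numbering is used throughout: C1 bears the pendant aryl ring (ring C), ring A is the fused 6,7-dimethoxybenzene ring (C4a–C8a), ring B is the saturated ring C1–C2–C3–C4–C4a–C8a. Assumption: which hand of the t-Bu-PHOX ligand gives (2R,3S)-6 is not derived here; both hands are commercial and the one that delivers (2R,3S)-6 is to be used.

## Analysis of the target

The target is (1R,2R,3R)-1-(3,4-dimethoxyphenyl)-6,7-dimethoxy-2,3-dimethyl-1,2,3,4-tetrahydronaphthalene, a 1-aryltetralin cyclolignan. Ring B carries three contiguous stereocentres: the aryl group at C1 is trans to the methyl at C2, and the methyls at C2 and C3 are cis. In any half-chair of ring B at least one of the three substituents is therefore axial, and the all-trans diastereomer is the likely thermodynamic sink. The only functional groups are four aryl methyl ethers, so nothing in the molecule can direct a reagent, and every stereocentre is a C–H/C–C centre that cannot be corrected late. The sensitive points are the electron-rich arenes (oxidation, over-alkylation) and the doubly benzylic C1–H. The hard part is absolute control of the cis-vicinal dimethyl pair C2/C3 without a long auxiliary sequence and without an epimerisable intermediate that drains into the all-trans series. The feature the route exploits: rings A and C are the same 3,4-dimethoxyphenyl unit and the C2/C3 methyls are cis, so once the C1–C8a bond is opened the chain C1–C2(Me)–C3(Me)–C4 is a meso 2,3-dimethylsuccinic unit. C1 and C4 then differ only in oxidation level.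

## Retrosynthetic reasoning

**C1–C8a (12 ⇒ 11).** The last bond cut is C1–C8a of ring B. C1 is doubly benzylic and para to a methoxy group of ring C, so its cation forms readily from carbinol 11 and is captured by ring A at the position para to a methoxy group. The closure has to set C1 trans to the C2 methyl; allylic-type strain in the benzylic cation should secure this, and the configuration of the carbinol carbon in 11 is irrelevant.

**C1–ring C (11 ⇒ 10 ⇒ 7 + 8).** Carbinol 11 comes from ketone 10 by hydride reduction, and 10 from acid 7 and aryl Grignard reagent 8 through acid chloride 9. The cut is placed at C1–aryl because C1 is then a carboxyl carbon, the oxidation level an anhydride delivers. The forward steps must not enolise C2.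

**Removal of the C4 oxygen (7 ⇒ 6).** C4 of the target is a methylene on ring A; in keto acid 6 it is an aryl ketone. The ketone must be removed before ring C is put on C1. If C1 and C4 were ever both benzylic C–O carbons bearing the same aryl group, the molecule would become symmetric again and the enantiomeric information would be lost.

**C4–C4a, the key cut (6 ⇒ 2 + 5).** Cutting the aryl–acyl bond of 6 leads to meso anhydride 2 and arylzinc reagent 5, made from bromide 3 through aryllithium 4. This is the point where the hidden mirror plane is used. Both stereocentres already exist in 2 with the correct cis relationship, and a chiral catalyst only has to choose between two enantiotopic carbonyl groups. One catalytic C–C coupling thus fixes the absolute configuration of C2 and C3 together, from a six-carbon achiral precursor.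

**Cis relationship (2 ⇒ 1).** Anhydride 2 comes from the tetrasubstituted alkene 1 by syn hydrogenation, which can only give the cis (meso) isomer.

## Alternatives that were turned down

Alternative 1: the textbook route. Disconnection: C1–C8a by cation cyclisation and C1–aryl by addition of Grignard reagent 8 to aldehyde A1, (2R,3R)-4-(3,4-dimethoxyphenyl)-2,3-dimethylbutanal, whose C2 and C3 are built one after the other by stoichiometric chiral-auxiliary enolate chemistry. Forward key step: acid-mediated Friedel–Crafts closure of the carbinol from A1. Turned down because it needs two separate stereo-setting events for two adjacent methyl-bearing carbons, plus attachment, removal and redox adjustment of the auxiliary. That is roughly ten steps to reach the point the present route reaches in three, and A1 is an α-branched aldehyde that can epimerise at C2.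

Alternative 2: oxidative dimerisation. Disconnection: C2–C3 and C1–C8a in one operation, from two molecules of (E)-1,2-dimethoxy-4-(prop-1-en-1-yl)benzene A2. Forward key step: single-electron oxidation of A2, β–β coupling of the radical cation with a second alkene, and 1,6-closure of the distonic radical cation onto the arene. Turned down on stereochemical grounds: the (E) geometry of both partners and the equatorial preference in the cyclising intermediate should place the two methyls trans, leading to the racemic diastereomer A3, (1R*,2R*,3S*)-1-(3,4-dimethoxyphenyl)-6,7-dimethoxy-2,3-dimethyltetralin. A freely diffusing radical cation offers no handle for absolute control, and cyclobutane and indane dimers compete.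

Alternative 3: dehydrogenative desymmetrisation. Disconnection: C1–C8a by C–H/C–H coupling in the meso hydrocarbon A4, (2R,3S)-1,4-bis(3,4-dimethoxyphenyl)-2,3-dimethylbutane, which can be bought. Forward key step: benzylic hydride abstraction by a quinone oxidant and Friedel–Crafts capture of the cation by the other ring. This is the shortest route on paper. Turned down because the two benzylic methylenes of A4 are enantiotopic and four bonds apart; an achiral hydride acceptor gives the racemate, and no chiral oxidant can be defended for this distinction. Aryl–aryl coupling to an eight-membered ring and over-oxidation to the naphthalene also compete.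

Key step: step 2

## Route

Step 1
Reactants: 1 2,3-dimethylmaleic anhydride
Product: 2 meso-2,3-dimethylsuccinic anhydride, (3R,4S)-3,4-dimethyloxolane-2,5-dione
Conditions: H2 (4 atm), 10 % Pd/C, EtOAc, rt
Reagents that add atoms: none
Why: Heterogeneous hydrogenation adds both hydrogens to one face of the tetrasubstituted alkene, so only the cis (meso) anhydride can form; this fixes the C2/C3 relative configuration of the target.

Step 2
Reactants: 2 meso-2,3-dimethylsuccinic anhydride; 3 4-bromo-1,2-dimethoxybenzene
Product: 6 (2R,3S)-4-(3,4-dimethoxyphenyl)-2,3-dimethyl-4-oxobutanoic acid, via aryllithium 4 (not isolated), via arylzinc triflate 5 (not isolated)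
Conditions: 3, n-BuLi, THF, −78 °C; Zn(OTf)2, −78 °C → rt; then 2, [Rh(cod)Cl]2 (4 mol %), t-Bu-PHOX (8 mol %, hand chosen to give 2R,3S), THF, 50 °C; 1 M HCl
Reagents that add atoms: none
Why: Monovalent rhodium carrying the chiral P,N ligand inserts into one of the two enantiotopic C(acyl)–O bonds of 2 to give an acyl rhodium carboxylate (trivalent rhodium); aryl transfer from zinc reagent 5 and reductive elimination then form the C4–C4a aryl ketone bond and release the zinc carboxylate of 6. The closest known reaction type is the rhodium- or palladium-catalysed enantioselective arylative opening of meso succinic anhydrides, cis-2,3-disubstituted ones included, with arylzinc reagents. The step closes no ring: it opens the anhydride ring, and ring B is closed in step 6. No stereocentre is created and neither existing one is touched, because only C(acyl)–O and C(acyl)–Rh bonds react. The ligand's choice of the carbonyl next to the (S)-configured carbon therefore turns the meso pair into the (2R,3S) acid and so fixes the absolute configuration of C3 and C2 of the target together. Three selectivities are needed: (a) discrimination of the enantiotopic carbonyls, secured by the ligand acting on a small, rigid substrate; (b) mono-arylation, secured because arylzinc reagents do not add to the ketone formed and the zinc carboxylate is inert to a second insertion; (c) no epimerisation α to the new ketone, secured by the non-basic zinc carboxylate medium and the moderate temperature. The precursor is a six-carbon meso compound one step from a commodity chemical.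

Step 3
Reactants: 6 (2R,3S)-4-(3,4-dimethoxyphenyl)-2,3-dimethyl-4-oxobutanoic acid
Product: 7 (2R,3R)-4-(3,4-dimethoxyphenyl)-2,3-dimethylbutanoic acid
Conditions: H2 (4 atm), 10 % Pd/C, AcOH, HClO4 (cat.), rt
Reagents that add atoms: none
Why: Hydrogenolysis of a p-alkoxyaryl ketone to the methylene proceeds through the benzylic alcohol and its γ-lactone on the palladium surface, without an enol or alkene at C3. After this step C3 is no longer epimerisable, and C4 and C1 are at clearly different oxidation levels (the descriptor at C3 changes from S to R only because the priorities change).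

Step 4
Reactants: 7 (2R,3R)-4-(3,4-dimethoxyphenyl)-2,3-dimethylbutanoic acid; 8 (3,4-dimethoxyphenyl)magnesium bromide
Product: 10 (2R,3R)-1,4-bis(3,4-dimethoxyphenyl)-2,3-dimethylbutan-1-one, via acid chloride 9 (not isolated)
Conditions: (COCl)2, DMF (cat.), CH2Cl2, 0 °C → rt, evaporate; then 8, Fe(acac)3 (3 mol %), THF, −78 °C
Reagents that add atoms: none
Why: The acid chloride forms under base-free conditions, and iron-catalysed acylation of an aryl Grignard reagent at −78 °C stops cleanly at the ketone. With no amine base and no warming, C2 is not enolised and ring A is not acylated by the acid chloride.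

Step 5
Reactants: 10 (2R,3R)-1,4-bis(3,4-dimethoxyphenyl)-2,3-dimethylbutan-1-one
Product: 11 (2R,3R)-1,4-bis(3,4-dimethoxyphenyl)-2,3-dimethylbutan-1-ol (both C1 epimers)
Conditions: NaBH4, MeOH/THF, 0 °C → rt
Reagents that add atoms: none
Why: Borohydride reduction of the aryl ketone is faster than enolisation at C2; the configuration of the new carbinol carbon does not matter because it is ionised in the next step.

Step 6
Reactants: 11 (2R,3R)-1,4-bis(3,4-dimethoxyphenyl)-2,3-dimethylbutan-1-ol
Product: 12 (1R,2R,3R)-1-(3,4-dimethoxyphenyl)-6,7-dimethoxy-2,3-dimethyl-1,2,3,4-tetrahydronaphthalene (target)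
Conditions: TFA (10 equiv), CH2Cl2, 0 °C → rt
Reagents that add atoms: none
Why: Intramolecular Friedel–Crafts alkylation: the p-alkoxybenzylic cation at C1 is captured by ring A para to a methoxy group, which closes the six-membered ring B and gives the 6,7-dimethoxy pattern. C1 is set by allylic-type strain in the cation: both low-energy chair-like transition states (aryl and C2 methyl both pseudoequatorial, or both pseudoaxial) give the 1,2-trans product. The cis closure would need the C2 methyl eclipsed with ring C or a 1,3-diaxial clash between ring C and the C3 methyl.

## Compound list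

1 | 2,3-dimethylmaleic anhydride (3,4-dimethylfuran-2,5-dione) | CC1=C(C)C(=O)OC1=O | starting material
2 | meso-2,3-dimethylsuccinic anhydride, (3R,4S)-3,4-dimethyloxolane-2,5-dione | C[C@H]1C(=O)OC(=O)[C@H]1C | intermediate
3 | 4-bromo-1,2-dimethoxybenzene | COc1ccc(Br)cc1OC | starting material
4 | (3,4-dimethoxyphenyl)lithium | [Li]c1ccc(OC)c(OC)c1 | intermediate
5 | (3,4-dimethoxyphenyl)zinc trifluoromethanesulfonate | COc1ccc([Zn]OS(=O)(=O)C(F)(F)F)cc1OC | intermediate
6 | (2R,3S)-4-(3,4-dimethoxyphenyl)-2,3-dimethyl-4-oxobutanoic acid | COc1ccc(C(=O)[C@@H](C)[C@H](C(=O)O)C)cc1OC | intermediate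
7 | (2R,3R)-4-(3,4-dimethoxyphenyl)-2,3-dimethylbutanoic acid | COc1ccc(C[C@@H](C)[C@H](C(=O)O)C)cc1OC | intermediate
8 | (3,4-dimethoxyphenyl)magnesium bromide | COc1ccc([Mg]Br)cc1OC | starting material
9 | (2R,3R)-4-(3,4-dimethoxyphenyl)-2,3-dimethylbutanoyl chloride | COc1ccc(C[C@@H](C)[C@H](C(=O)Cl)C)cc1OC | intermediate
10 | (2R,3R)-1,4-bis(3,4-dimethoxyphenyl)-2,3-dimethylbutan-1-one | COc1ccc(C[C@@H](C)[C@H](C(=O)c2ccc(OC)c(OC)c2)C)cc1OC | intermediate
11 | (2R,3R)-1,4-bis(3,4-dimethoxyphenyl)-2,3-dimethylbutan-1-ol (both C1 epimers) | COc1ccc(C[C@@H](C)[C@H](C(O)c2ccc(OC)c(OC)c2)C)cc1OC | intermediate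
12 | (1R,2R,3R)-1-(3,4-dimethoxyphenyl)-6,7-dimethoxy-2,3-dimethyl-1,2,3,4-tetrahydronaphthalene | COc1ccc([C@@H]2c3cc(OC)c(OC)cc3C[C@@H](C)[C@H]2C)cc1OC | target

## Step count and risk

Total step count: 6. Longest linear sequence: 6 steps (1 → 12); compounds 3 and 8 are purchased and enter directly.

**Step 2 (key step).** The electron-rich arylzinc reagent may give incomplete discrimination between the enantiotopic carbonyls, or slow transmetalation may let protodemetalation of 5 compete. Acid 7 offers a point for enrichment by crystallisation if needed. Fallback, setting out from 2 and returning at 7: desymmetrise 2 by cinchona-alkaloid-catalysed methanolysis ((DHQD)2AQN or its pseudo-enantiomer, MeOH, Et2O, −20 °C) to the hemiester (2S,3R)-4-methoxy-2,3-dimethyl-4-oxobutanoic acid F1. Convert its free acid with oxalyl chloride into methyl (2R,3S)-4-chloro-2,3-dimethyl-4-oxobutanoate F2 and couple with Grignard reagent 8 under Fe(acac)3 catalysis at −78 °C to give the keto ester methyl (2R,3S)-4-(3,4-dimethoxyphenyl)-2,3-dimethyl-4-oxobutanoate F3. Hydrogenolyse the ketone as in step 3 to methyl (2R,3R)-4-(3,4-dimethoxyphenyl)-2,3-dimethylbutanoate F4, and saponify with LiOH to reach 7. Here the enantiotopic carbonyls are distinguished by an organocatalyst and the aryl group is introduced in a separate, non-stereogenic step.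

**Step 6.** Proton loss from the benzylic cation toward C2 followed by reprotonation would erode C2, and facial selectivity at C1 could be incomplete because one methyl must be axial in either transition state. Fallback, setting out from acid chloride 9 (made from 7 as in the first stage of step 4) and returning at 12: close ring B first by intramolecular acylation (SnCl4, CH2Cl2, −78 → 0 °C) to the tetralone (2R,3R)-6,7-dimethoxy-2,3-dimethyl-3,4-dihydronaphthalen-1(2H)-one F7. Reduce with NaBH4 to (2R,3R)-6,7-dimethoxy-2,3-dimethyl-1,2,3,4-tetrahydronaphthalen-1-ol F8, then ionise F8 with TFA in the presence of excess 1,2-dimethoxybenzene. The external arene attacks the cyclic C1 cation anti to the C2 methyl, which again gives the 1,2-trans product 12, now with C1–ring C as the last bond formed.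

**Step 4.** Ring A could be acylated prematurely by the acid chloride, or a ketene could form from 9 with loss of configuration at C2; homocoupling of 8 lowers the yield. Fallback, setting out from 7 and returning at 10: couple 7 with N,O-dimethylhydroxylamine hydrochloride (EDC·HCl, N-methylmorpholine, CH2Cl2) to the Weinreb amide (2R,3R)-4-(3,4-dimethoxyphenyl)-N-methoxy-N,2,3-trimethylbutanamide F6, and add Grignard reagent 8 (THF, 0 °C); the chelated tetrahedral adduct collapses to 10 only on work-up, so no acid chloride is involved.

**Step 3.** Acid-catalysed enolisation of the aryl ketone could erode C3 before the carbonyl is removed, or the reaction could stall at the benzylic lactone. Fallback, setting out from 6 and returning at 7: convert the ketone with ethane-1,2-dithiol and BF3·OEt2 into the dithiolane (2R,3S)-3-[2-(3,4-dimethoxyphenyl)-1,3-dithiolan-2-yl]-2-methylbutanoic acid F5 and desulfurise with Raney Ni in ethanol, a carbon–sulfur hydrogenolysis that needs neither a benzylic cation nor a strong acid.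

## Further compounds

F1 | step 2 | (2S,3R)-4-methoxy-2,3-dimethyl-4-oxobutanoic acid | OC(=O)[C@@H](C)[C@H](C(=O)OC)C
F2 | step 2 | methyl (2R,3S)-4-chloro-2,3-dimethyl-4-oxobutanoate | ClC(=O)[C@@H](C)[C@H](C(=O)OC)C
F3 | step 2 | methyl (2R,3S)-4-(3,4-dimethoxyphenyl)-2,3-dimethyl-4-oxobutanoate | COc1ccc(C(=O)[C@@H](C)[C@H](C(=O)OC)C)cc1OC
F4 | step 2 | methyl (2R,3R)-4-(3,4-dimethoxyphenyl)-2,3-dimethylbutanoate | COc1ccc(C[C@@H](C)[C@H](C(=O)OC)C)cc1OC
F5 | step 3 | (2R,3S)-3-[2-(3,4-dimethoxyphenyl)-1,3-dithiolan-2-yl]-2-methylbutanoic acid | COc1ccc(C2(SCCS2)[C@@H](C)[C@H](C(=O)O)C)cc1OC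
F6 | step 4 | (2R,3R)-4-(3,4-dimethoxyphenyl)-N-methoxy-N,2,3-trimethylbutanamide | COc1ccc(C[C@@H](C)[C@H](C(=O)N(C)OC)C)cc1OC
F7 | step 6 | (2R,3R)-6,7-dimethoxy-2,3-dimethyl-3,4-dihydronaphthalen-1(2H)-one | O=C1c2cc(OC)c(OC)cc2C[C@@H](C)[C@H]1C
F8 | step 6 | (2R,3R)-6,7-dimethoxy-2,3-dimethyl-1,2,3,4-tetrahydronaphthalen-1-ol (both C1 epimers) | OC1c2cc(OC)c(OC)cc2C[C@@H](C)[C@H]1C
A1 | alternative 1 | (2R,3R)-4-(3,4-dimethoxyphenyl)-2,3-dimethylbutanal | COc1ccc(C[C@@H](C)[C@H](C=O)C)cc1OC
A2 | alternative 2 | (E)-1,2-dimethoxy-4-(prop-1-en-1-yl)benzene | COc1ccc(/C=C/C)cc1OC
A3 | alternative 2 | (1R*,2R*,3S*)-1-(3,4-dimethoxyphenyl)-6,7-dimethoxy-2,3-dimethyl-1,2,3,4-tetrahydronaphthalene (racemate, one enantiomer drawn) | COc1ccc([C@@H]2c3cc(OC)c(OC)cc3C[C@H](C)[C@H]2C)cc1OC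
A4 | alternative 3 | (2R,3S)-1,4-bis(3,4-dimethoxyphenyl)-2,3-dimethylbutane (meso) | COc1ccc(C[C@@H](C)[C@H](Cc2ccc(OC)c(OC)c2)C)cc1OC
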